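**Retrosynthetic overview**
- The acid comes from its ethyl ester, and the α-methylene group from a Mannich/elimination sequence on a 2,5-trans oxan-2-yl acetate.
- The only ring (the tetrahydropyran) is closed late by a reversible intramolecular oxa-Michael addition of a δ-hydroxy (E)-enoate (O1–C2 bond); C5 controls C2.
- The enoate comes from a Wittig reaction on an aldehyde made by two-carbon homologation (LiCH2CN, then i-Bu2AlH) of a β-branched primary iodide.
- C5, the first stereocentre, comes from lipase-catalysed desymmetrising acetylation of the prochiral 2-homofarnesylpropane-1,3-diol.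
- The diol comes from diethyl malonate and homofarnesyl iodide, itself made from (2E,6E)-farnesol by one-carbon homologation.

Assumption: Burkholderia cepacia lipase acetylates the pro-R hydroxymethyl arm of the prochiral diol (its usual preference for β-branched primary alcohols), giving the (R)-monoacetate; this sense is predicted from the empirical rule, not verified for this substrate, and the first fallback covers the opposite outcome.

**Route**

Step 1
Reactants: 1 (2E,6E)-farnesol [(2E,6E)-3,7,11-trimethyldodeca-2,6,10-trien-1-ol]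
Product: 2 (2E,6E)-farnesal [(2E,6E)-3,7,11-trimethyldodeca-2,6,10-trienal]
Conditions: PhI(OAc)2 (1.1 equiv), TEMPO (10 mol%), CH2Cl2, rt
Reagents that add atoms: none
Why: The TEMPO/hypervalent-iodine oxidation turns the primary allylic alcohol into the enal under non-acidic conditions, so the trisubstituted alkenes and the 2E geometry are untouched.

Step 2
Reactants: 2 (2E,6E)-farnesal
Product: 3 (3E,7E)-4,8,12-trimethyltrideca-1,3,7,11-tetraene
Conditions: MePPh3Br, KOtBu, THF, 0 °C to rt
Reagents that add atoms: methyltriphenylphosphonium bromide, C[P+](c1ccccc1)(c1ccccc1)c1ccccc1.[Br-]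
Why: Wittig methylenation with the non-stabilised ylide adds the extra carbon as a terminal vinyl group without disturbing the existing E-alkenes.

Step 3
Reactants: 3 (3E,7E)-4,8,12-trimethyltrideca-1,3,7,11-tetraene
Product: 5 (3E,7E)-homofarnesol [(3E,7E)-4,8,12-trimethyltrideca-3,7,11-trien-1-ol], via alkylborane 4 (not isolated)
Conditions: 9-BBN, THF, 0 °C to rt; then NaOH, H2O2, H2O, 0 °C to rt
Reagents that add atoms: hydrogen peroxide, OO
Why: Anti-Markovnikov hydroboration–oxidation with the bulky 9-BBN selects the only monosubstituted alkene over the three trisubstituted ones and gives the primary homoallylic alcohol.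

Step 4
Reactants: 5 (3E,7E)-homofarnesol
Product: 6 (3E,7E)-homofarnesyl iodide [(3E,7E)-1-iodo-4,8,12-trimethyltrideca-3,7,11-triene]
Conditions: I2, PPh3, imidazole, CH2Cl2, 0 °C to rt, dark
Reagents that add atoms: iodine, II
Why: Appel-type iodination replaces the primary hydroxyl by iodide through SN2 attack on the alkoxyphosphonium ion under neutral conditions.

Step 5
Reactants: 6 (3E,7E)-homofarnesyl iodide; 7 diethyl malonate
Product: 9 diethyl 2-[(3E,7E)-4,8,12-trimethyltrideca-3,7,11-trienyl]malonate, via sodium malonate enolate 8 (not isolated)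
Conditions: 7 (2 equiv), NaH (1.8 equiv), THF/DMF, 0 °C; then 6, 60 °C
Reagents that add atoms: none
Why: In this malonic ester alkylation the soft enolate displaces the unhindered primary iodide by SN2, and the excess of malonate suppresses dialkylation.

Step 6
Reactants: 9 diethyl 2-[(3E,7E)-4,8,12-trimethyltrideca-3,7,11-trienyl]malonate
Product: 10 2-[(3E,7E)-4,8,12-trimethyltrideca-3,7,11-trienyl]propane-1,3-diol (achiral, with two enantiotopic CH2OH arms)
Conditions: LiAlH4, THF, 0 °C to reflux; H2O/NaOH work-up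
Reagents that add atoms: none
Why: Hydride reduction of both esters gives the prochiral 2-substituted propane-1,3-diol needed for desymmetrisation.

Step 7
Reactants: 10 2-[(3E,7E)-4,8,12-trimethyltrideca-3,7,11-trienyl]propane-1,3-diol
Product: 11 (2R,5E,9E)-2-(hydroxymethyl)-6,10,14-trimethylpentadeca-5,9,13-trienyl acetate
Conditions: lipase PS (Burkholderia cepacia lipase, immobilised), vinyl acetate (5 equiv), t-BuOMe, 25 °C, stopped at about 10% diacetate
Reagents that add atoms: vinyl acetate, C=COC(C)=O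
Why: In this enzymatic desymmetrisation the lipase, a chiral catalyst, transfers acetyl from the irreversible donor vinyl acetate to the pro-R hydroxymethyl arm only, which creates the C5 stereocentre, while slight over-acetylation consumes the minor enantiomer and raises the ee.

Step 8
Reactants: 11 (2R,5E,9E)-2-(hydroxymethyl)-6,10,14-trimethylpentadeca-5,9,13-trienyl acetate
Product: 12 (2S,5E,9E)-2-(iodomethyl)-6,10,14-trimethylpentadeca-5,9,13-trienyl acetate
Conditions: I2, PPh3, imidazole, CH2Cl2, 0 °C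
Reagents that add atoms: iodine, II
Why: Appel-type iodination at the primary carbon is fast enough to outrun acyl migration and leaves the stereocentre untouched, the descriptor changing from R to S only because CH2I outranks CH2OAc.

Step 9
Reactants: 12 (2S,5E,9E)-2-(iodomethyl)-6,10,14-trimethylpentadeca-5,9,13-trienyl acetate
Product: 13 (2S,5E,9E)-2-(iodomethyl)-6,10,14-trimethylpentadeca-5,9,13-trien-1-ol
Conditions: K2CO3 (0.3 equiv), MeOH, 0 °C
Reagents that add atoms: none
Why: Base-catalysed transesterification removes the acetate, which would not survive the carbanion chemistry ahead, and four-membered closure to an oxetane is too slow at 0 °C to compete.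

Step 10
Reactants: 13 (2S,5E,9E)-2-(iodomethyl)-6,10,14-trimethylpentadeca-5,9,13-trien-1-ol
Product: 14 tert-butyl{[(2S,5E,9E)-2-(iodomethyl)-6,10,14-trimethylpentadeca-5,9,13-trienyl]oxy}dimethylsilane
Conditions: TBSCl, imidazole, CH2Cl2, 0 °C to rt
Reagents that add atoms: tert-butyldimethylsilyl chloride, CC(C)(C)[Si](C)(C)Cl
Why: Standard silylation masks the future ring oxygen as a base-stable silyl ether.

Step 11
Reactants: 14 tert-butyl{[(2S,5E,9E)-2-(iodomethyl)-6,10,14-trimethylpentadeca-5,9,13-trienyl]oxy}dimethylsilane; 15 acetonitrile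
Product: 17 (4R,7E,11E)-4-{[tert-butyl(dimethyl)silyl]oxymethyl}-8,12,16-trimethylheptadeca-7,11,15-trienenitrile, via lithioacetonitrile 16 (not isolated)
Conditions: 15 (4 equiv), n-BuLi (3.8 equiv), THF, −78 °C; then 14, −78 to 0 °C
Reagents that add atoms: none
Why: SN2 alkylation of the small, strongly nucleophilic nitrile-stabilised carbanion at the primary iodide adds C3 and C2, and the neighbouring stereocentre is neither the reacting carbon nor acidic.

Step 12
Reactants: 17 (4R,7E,11E)-4-{[tert-butyl(dimethyl)silyl]oxymethyl}-8,12,16-trimethylheptadeca-7,11,15-trienenitrile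
Product: 19 (4R,7E,11E)-4-{[tert-butyl(dimethyl)silyl]oxymethyl}-8,12,16-trimethylheptadeca-7,11,15-trienal, via N-aluminoimine 18 (not isolated)
Conditions: i-Bu2AlH (1.3 equiv), CH2Cl2, −78 °C; then aq. tartaric acid, 0 °C to rt
Reagents that add atoms: water, O
Why: Partial hydride reduction of the nitrile stops at the N-aluminoimine, which is hydrolysed to the aldehyde on work-up.

Step 13
Reactants: 19 (4R,7E,11E)-4-{[tert-butyl(dimethyl)silyl]oxymethyl}-8,12,16-trimethylheptadeca-7,11,15-trienal; 20 ethyl (triphenylphosphoranylidene)acetate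
Product: 21 ethyl (2E,6S,9E,13E)-6-{[tert-butyl(dimethyl)silyl]oxymethyl}-10,14,18-trimethylnonadeca-2,9,13,17-tetraenoate
Conditions: 20 (1.5 equiv), CH2Cl2, rt
Reagents that add atoms: none
Why: Wittig olefination with the stabilised ylide gives the (E)-enoate, and any trace of Z-isomer converges later in the reversible ring closure (the descriptor becomes S only through a priority change).

Step 14
Reactants: 21 ethyl (2E,6S,9E,13E)-6-{[tert-butyl(dimethyl)silyl]oxymethyl}-10,14,18-trimethylnonadeca-2,9,13,17-tetraenoate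
Product: 22 ethyl (2E,6S,9E,13E)-6-(hydroxymethyl)-10,14,18-trimethylnonadeca-2,9,13,17-tetraenoate
Conditions: HF·pyridine, pyridine, THF, 0 °C to rt
Reagents that add atoms: none
Why: Pyridine-buffered fluoride desilylation frees the primary alcohol without acid-induced cyclisation of the polyene or premature conjugate addition.

Step 15
Reactants: 22 ethyl (2E,6S,9E,13E)-6-(hydroxymethyl)-10,14,18-trimethylnonadeca-2,9,13,17-tetraenoate
Product: 23 ethyl 2-[(2S,5R)-5-[(3E,7E)-4,8,12-trimethyltrideca-3,7,11-trienyl]oxan-2-yl]acetate (2,5-trans)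
Conditions: KOtBu (0.2 equiv), THF, −20 °C to rt; AcOH quench; chromatography to remove the minor cis isomer
Reagents that add atoms: none
Why: The 6-exo-trig intramolecular oxa-Michael addition forms the O1–C2 bond reversibly under alkoxide catalysis, so the product settles in the chair with both substituents equatorial (estimated about 10:1), which sets C2 as S under control of C5.

Step 16
Reactants: 23 ethyl 2-[(2S,5R)-5-[(3E,7E)-4,8,12-trimethyltrideca-3,7,11-trienyl]oxan-2-yl]acetate
Product: 25 ethyl 3-(dimethylamino)-2-[(2S,5R)-5-[(3E,7E)-4,8,12-trimethyltrideca-3,7,11-trienyl]oxan-2-yl]propanoate (both epimers at the new α-carbon), via lithium enolate 24 (not isolated)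
Conditions: LiN(i-Pr)2 (1.2 equiv), THF, −78 °C; then CH2=NMe2+ I− (2.5 equiv), −78 to −20 °C
Reagents that add atoms: Eschenmoser's salt (dimethylmethylideneammonium iodide), C=[N+](C)C.[I-]
Why: The Mannich reaction of the ester enolate with the iminium salt installs the future methylene carbon, the cold β-alkoxy enolate does not expel the ring oxygen, and the uncontrolled α-stereocentre is destroyed in the next step.

Step 17
Reactants: 25 ethyl 3-(dimethylamino)-2-[(2S,5R)-5-[(3E,7E)-4,8,12-trimethyltrideca-3,7,11-trienyl]oxan-2-yl]propanoate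
Product: 27 ethyl 2-[(2S,5R)-5-[(3E,7E)-4,8,12-trimethyltrideca-3,7,11-trienyl]oxan-2-yl]prop-2-enoate, via trimethylammonium iodide 26 (not isolated)
Conditions: MeI (10 equiv), CH2Cl2, rt; then DBU (1.5 equiv), CH2Cl2, 0 °C to rt
Reagents that add atoms: none
Why: Exhaustive N-methylation followed by base-induced E1cB (Hofmann-type) elimination expels trimethylamine, a far better leaving group than the ring alkoxide, and unveils the α-methylene ester.

Step 18
Reactants: 27 ethyl 2-[(2S,5R)-5-[(3E,7E)-4,8,12-trimethyltrideca-3,7,11-trienyl]oxan-2-yl]prop-2-enoate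
Product: 29 2-[(2S,5R)-5-[(3E,7E)-4,8,12-trimethyltrideca-3,7,11-trienyl]oxan-2-yl]prop-2-enoic acid (target), via lithium carboxylate 28 (not isolated)
Conditions: LiOH·H2O (3 equiv), THF/H2O 3:1, rt; then 1 M HCl to pH 3, 0 °C
Reagents that add atoms: lithium hydroxide, [Li+].[OH-]
Why: Saponification followed by mild acidification gives the acid, C2 cannot epimerise because the acrylate has no α-hydrogen, and the α-branched acrylate resists conjugate addition of hydroxide.

**Compound list**

1 | (2E,6E)-farnesol, (2E,6E)-3,7,11-trimethyldodeca-2,6,10-trien-1-ol | OC/C=C(\C)CC/C=C(\C)CCC=C(C)C | starting material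
2 | (2E,6E)-farnesal, (2E,6E)-3,7,11-trimethyldodeca-2,6,10-trienal | O=C/C=C(\C)CC/C=C(\C)CCC=C(C)C | intermediate
3 | (3E,7E)-4,8,12-trimethyltrideca-1,3,7,11-tetraene | C=C/C=C(\C)CC/C=C(\C)CCC=C(C)C | intermediate
4 | B-[(3E,7E)-4,8,12-trimethyltrideca-3,7,11-trienyl]-9-borabicyclo[3.3.1]nonane (alkylborane, not isolated) | B1(CC/C=C(\C)CC/C=C(\C)CCC=C(C)C)C2CCCC1CCC2 | intermediate
5 | (3E,7E)-homofarnesol, (3E,7E)-4,8,12-trimethyltrideca-3,7,11-trien-1-ol | OCC/C=C(\C)CC/C=C(\C)CCC=C(C)C | intermediate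
6 | (3E,7E)-homofarnesyl iodide, (3E,7E)-1-iodo-4,8,12-trimethyltrideca-3,7,11-triene | ICC/C=C(\C)CC/C=C(\C)CCC=C(C)C | intermediate
7 | diethyl malonate | CCOC(=O)CC(=O)OCC | starting material
8 | sodium enolate of diethyl malonate, NaCH(CO2Et)2 (not isolated) | CCOC(=O)[CH-]C(=O)OCC.[Na+] | intermediate
9 | diethyl 2-[(3E,7E)-4,8,12-trimethyltrideca-3,7,11-trienyl]malonate | CCOC(=O)C(CC/C=C(\C)CC/C=C(\C)CCC=C(C)C)C(=O)OCC | intermediate
10 | 2-[(3E,7E)-4,8,12-trimethyltrideca-3,7,11-trienyl]propane-1,3-diol (achiral) | OCC(CO)CC/C=C(\C)CC/C=C(\C)CCC=C(C)C | intermediate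
11 | (2R,5E,9E)-2-(hydroxymethyl)-6,10,14-trimethylpentadeca-5,9,13-trienyl acetate | CC(=O)OC[C@@H](CO)CC/C=C(\C)CC/C=C(\C)CCC=C(C)C | intermediate
12 | (2S,5E,9E)-2-(iodomethyl)-6,10,14-trimethylpentadeca-5,9,13-trienyl acetate | CC(=O)OC[C@@H](CI)CC/C=C(\C)CC/C=C(\C)CCC=C(C)C | intermediate
13 | (2S,5E,9E)-2-(iodomethyl)-6,10,14-trimethylpentadeca-5,9,13-trien-1-ol | OC[C@@H](CI)CC/C=C(\C)CC/C=C(\C)CCC=C(C)C | intermediate
14 | tert-butyl{[(2S,5E,9E)-2-(iodomethyl)-6,10,14-trimethylpentadeca-5,9,13-trienyl]oxy}dimethylsilane | CC(C)(C)[Si](C)(C)OC[C@@H](CI)CC/C=C(\C)CC/C=C(\C)CCC=C(C)C | intermediate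
15 | acetonitrile | CC#N | starting material
16 | lithioacetonitrile, LiCH2CN (not isolated) | [Li]CC#N | intermediate
17 | (4R,7E,11E)-4-{[tert-butyl(dimethyl)silyl]oxymethyl}-8,12,16-trimethylheptadeca-7,11,15-trienenitrile | CC(C)(C)[Si](C)(C)OC[C@@H](CCC#N)CC/C=C(\C)CC/C=C(\C)CCC=C(C)C | intermediate
18 | N-(diisobutylalumino)imine of aldehyde 19 (not isolated) | CC(C)(C)[Si](C)(C)OC[C@@H](CCC=N[Al](CC(C)C)CC(C)C)CC/C=C(\C)CC/C=C(\C)CCC=C(C)C | intermediate
19 | (4R,7E,11E)-4-{[tert-butyl(dimethyl)silyl]oxymethyl}-8,12,16-trimethylheptadeca-7,11,15-trienal | CC(C)(C)[Si](C)(C)OC[C@@H](CCC=O)CC/C=C(\C)CC/C=C(\C)CCC=C(C)C | intermediate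
20 | ethyl (triphenylphosphoranylidene)acetate | CCOC(=O)C=P(c1ccccc1)(c1ccccc1)c1ccccc1 | starting material
21 | ethyl (2E,6S,9E,13E)-6-{[tert-butyl(dimethyl)silyl]oxymethyl}-10,14,18-trimethylnonadeca-2,9,13,17-tetraenoate | CC(C)(C)[Si](C)(C)OC[C@@H](CC/C=C/C(=O)OCC)CC/C=C(\C)CC/C=C(\C)CCC=C(C)C | intermediate
22 | ethyl (2E,6S,9E,13E)-6-(hydroxymethyl)-10,14,18-trimethylnonadeca-2,9,13,17-tetraenoate | OC[C@@H](CC/C=C/C(=O)OCC)CC/C=C(\C)CC/C=C(\C)CCC=C(C)C | intermediate
23 | ethyl 2-[(2S,5R)-5-[(3E,7E)-4,8,12-trimethyltrideca-3,7,11-trienyl]oxan-2-yl]acetate (2,5-trans) | CCOC(=O)C[C@@H]1CC[C@@H](CC/C=C(\C)CC/C=C(\C)CCC=C(C)C)CO1 | intermediate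
24 | lithium enolate of ester 23 (not isolated) | CCOC(O[Li])=C[C@@H]1CC[C@@H](CC/C=C(\C)CC/C=C(\C)CCC=C(C)C)CO1 | intermediate
25 | ethyl 3-(dimethylamino)-2-[(2S,5R)-5-[(3E,7E)-4,8,12-trimethyltrideca-3,7,11-trienyl]oxan-2-yl]propanoate (both α-epimers) | CCOC(=O)C(CN(C)C)[C@@H]1CC[C@@H](CC/C=C(\C)CC/C=C(\C)CCC=C(C)C)CO1 | intermediate
26 | trimethylammonium iodide of amine 25 (not isolated) | CCOC(=O)C(C[N+](C)(C)C)[C@@H]1CC[C@@H](CC/C=C(\C)CC/C=C(\C)CCC=C(C)C)CO1.[I-] | intermediate
27 | ethyl 2-[(2S,5R)-5-[(3E,7E)-4,8,12-trimethyltrideca-3,7,11-trienyl]oxan-2-yl]prop-2-enoate | C=C(C(=O)OCC)[C@@H]1CC[C@@H](CC/C=C(\C)CC/C=C(\C)CCC=C(C)C)CO1 | intermediate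
28 | lithium 2-[(2S,5R)-5-[(3E,7E)-4,8,12-trimethyltrideca-3,7,11-trienyl]oxan-2-yl]prop-2-enoate (not isolated) | C=C(C(=O)[O-])[C@@H]1CC[C@@H](CC/C=C(\C)CC/C=C(\C)CCC=C(C)C)CO1.[Li+] | intermediate
29 | 2-[(2S,5R)-5-[(3E,7E)-4,8,12-trimethyltrideca-3,7,11-trienyl]oxan-2-yl]prop-2-enoic acid | C=C(C(=O)O)[C@@H]1CC[C@@H](CC/C=C(\C)CC/C=C(\C)CCC=C(C)C)CO1 | target

**Step count and risks**

Total step count: 18. Longest linear sequence: 18 steps (1 to 29); 7, 15 and 20 enter directly as purchased materials.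

Three steps most likely to fail:

Step 7 (lipase desymmetrisation; the risks are insufficient ee, the opposite sense, or acyl migration in 11). The fallback sets out from 10 and comes back at 14. Both hydroxyls of 10 are acetylated (Ac2O, pyridine, DMAP) to the diacetate F1. The same lipase then hydrolyses one enantiotopic ester in pH 7 phosphate buffer/acetone; it attacks the arm that acetylation would have esterified and so leaves the (S)-monoacetate F2, with the free hydroxyl on the future C6 arm. Silylation (TBSCl, imidazole) gives the silyl ether acetate F3, methanolysis (K2CO3, MeOH) gives the silyl ether alcohol F4, and Appel iodination (I2, PPh3, imidazole) of F4 gives 14. If the acetylation of step 7 itself delivers F2 instead of 11, that material enters the same sequence at F2.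

Step 11 (SN2 of LiCH2CN at a β-branched primary iodide; the risks are E2 elimination and double alkylation). The fallback sets out from 14 and comes back at 19. Malonic ester homologation with the softer, less basic nucleophile (7, NaH, DMF, 60 °C) gives the alkylated malonate F5. Krapcho dealkoxycarbonylation (LiCl, wet DMSO, 150 °C) gives the ethyl ester F6. Reduction with i-Bu2AlH in toluene at −78 °C then gives aldehyde 19.

Step 16 (Mannich reaction of a β-alkoxy ester enolate; the risks are β-elimination that opens the ring and incomplete conversion). The fallback sets out from 19 and comes back at 27; it replaces steps 13 to 17 and never exposes an ester next to the ring oxygen to strong base. Knoevenagel condensation of 19 with 7 (piperidine, AcOH, toluene, reflux with water removal) gives the alkylidenemalonate F7. HF·pyridine frees the hydroxy alkylidenemalonate F8, which on addition of Et3N closes by reversible oxa-Michael addition to the 2,5-trans oxanyl malonate F9. One equivalent of KOH in EtOH gives the malonic half-ester F10. Decarboxylative Mannich methylenation (paraformaldehyde, Et2NH, EtOAc, reflux) then delivers 27.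

**Further compounds**

F1 | step 7 | 2-[(3E,7E)-4,8,12-trimethyltrideca-3,7,11-trienyl]propane-1,3-diyl diacetate (achiral) | CC(=O)OCC(COC(C)=O)CC/C=C(\C)CC/C=C(\C)CCC=C(C)C
F2 | step 7 | (2S,5E,9E)-2-(hydroxymethyl)-6,10,14-trimethylpentadeca-5,9,13-trienyl acetate | OC[C@@H](COC(C)=O)CC/C=C(\C)CC/C=C(\C)CCC=C(C)C
F3 | step 7 | (2R,5E,9E)-2-{[tert-butyl(dimethyl)silyl]oxymethyl}-6,10,14-trimethylpentadeca-5,9,13-trienyl acetate | CC(C)(C)[Si](C)(C)OC[C@@H](COC(C)=O)CC/C=C(\C)CC/C=C(\C)CCC=C(C)C
F4 | step 7 | (2R,5E,9E)-2-{[tert-butyl(dimethyl)silyl]oxymethyl}-6,10,14-trimethylpentadeca-5,9,13-trien-1-ol | CC(C)(C)[Si](C)(C)OC[C@@H](CO)CC/C=C(\C)CC/C=C(\C)CCC=C(C)C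
F5 | step 11 | diethyl 2-[(2R,5E,9E)-2-{[tert-butyl(dimethyl)silyl]oxymethyl}-6,10,14-trimethylpentadeca-5,9,13-trienyl]malonate | CC(C)(C)[Si](C)(C)OC[C@@H](CC(C(=O)OCC)C(=O)OCC)CC/C=C(\C)CC/C=C(\C)CCC=C(C)C
F6 | step 11 | ethyl (4R,7E,11E)-4-{[tert-butyl(dimethyl)silyl]oxymethyl}-8,12,16-trimethylheptadeca-7,11,15-trienoate | CC(C)(C)[Si](C)(C)OC[C@@H](CCC(=O)OCC)CC/C=C(\C)CC/C=C(\C)CCC=C(C)C
F7 | step 16 | diethyl 2-[(4R,7E,11E)-4-{[tert-butyl(dimethyl)silyl]oxymethyl}-8,12,16-trimethylheptadeca-7,11,15-trienylidene]malonate | CC(C)(C)[Si](C)(C)OC[C@@H](CCC=C(C(=O)OCC)C(=O)OCC)CC/C=C(\C)CC/C=C(\C)CCC=C(C)C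
F8 | step 16 | diethyl 2-[(4R,7E,11E)-4-(hydroxymethyl)-8,12,16-trimethylheptadeca-7,11,15-trienylidene]malonate | OC[C@@H](CCC=C(C(=O)OCC)C(=O)OCC)CC/C=C(\C)CC/C=C(\C)CCC=C(C)C
F9 | step 16 | diethyl 2-[(2S,5R)-5-[(3E,7E)-4,8,12-trimethyltrideca-3,7,11-trienyl]oxan-2-yl]malonate | CCOC(=O)C(C(=O)OCC)[C@@H]1CC[C@@H](CC/C=C(\C)CC/C=C(\C)CCC=C(C)C)CO1
F10 | step 16 | 3-ethoxy-3-oxo-2-[(2S,5R)-5-[(3E,7E)-4,8,12-trimethyltrideca-3,7,11-trienyl]oxan-2-yl]propanoic acid (both epimers at the malonate carbon) | CCOC(=O)C(C(=O)O)[C@@H]1CC[C@@H](CC/C=C(\C)CC/C=C(\C)CCC=C(C)C)CO1
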